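**Plan**

- Retrosynthesis (labdane numbering): cut the stearate at O15, then the C4–C18 methyl bond and the C8=C17 methylene. Next cut C1–C2 and C5–C10 together, which opens ring A and ring B to a 1,3,9-decatriene. Then cut the diene at C3–C4 and C4–C19 back to a C5 aldehyde, cut C6–C7, and last cut C8–C9 to ethyl glyoxylate and (S)-citronellol.
- Enabling feature: ring A can carry a C3=C4 double bond conjugated with the C19 carboxyl, so C2–C3–C4–C5 is a 2-carboxy-diene. C10 with its methyl (C20) and C1 is an isopropenyl dienophile, and C6–C9 of ring B is the four-carbon tether.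
- Forward: a glyoxylate–ene reaction on the prenyl end of citronellol makes C8–C9 and the isopropenyl group. The chain is grown to the diene ester, one thermal cycloaddition closes ring A and ring B at once, and then follow the C8 methylene, the C4 methyl and the stearate.
- Stereochemistry: C13 comes from (S)-citronellol, C8 and C9 from the BINOL–titanium catalyst. C5 and C10 are relayed from C9 in the cycloaddition, with the C8 silyloxy group as an equatorial anchor. C4 is set by methylation of the enediolate anti to the C10 methyl.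
- Helpers: the C8 silyloxy group (later ketone, then methylene) and the C3=C4 unsaturation (consumed in the reductive methylation).

Key step: step 10

Remark: labdane numbering (C1–C20) is used for all intermediates; ethyl glyoxylate is taken from its commercial toluene solution and cracked before use.

**Route**

Step 1
Reactants: 1 (S)-citronellol
Product: 2 (S)-citronellyl triisopropylsilyl ether
Conditions: i-Pr3SiCl, imidazole, DMF, rt
Reagents that add atoms: triisopropylsilyl chloride, CC(C)[Si](Cl)(C(C)C)C(C)C
Why: Imidazole-promoted silylation of a primary alcohol; the triisopropylsilyl ether is chosen because it should survive Lewis acid, hydride, dilute aqueous acid and dissolving metal.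

Step 2
Reactants: 2 (S)-citronellyl triisopropylsilyl ether; 3 ethyl glyoxylate
Product: 4 ethyl (2S,3R)-2-hydroxy-4-methyl-3-[(3S)-3-methyl-5-(triisopropylsilyloxy)pentyl]pent-4-enoate
Conditions: (S)-BINOL (10 mol %), TiCl2(O-i-Pr)2 (10 mol %), 4 Å MS, CH2Cl2, −30 °C
Reagents that add atoms: none
Why: Catalytic enantioselective glyoxylate–ene reaction: the trisubstituted alkene bonds through its less substituted carbon (C9) while a methyl hydrogen moves to oxygen, so C8–C9 and the isopropenyl group form together, and the BINOL–titanium catalyst should set the (2S) carbinol with the syn relation to C9.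

Step 3
Reactants: 4 ene adduct
Product: 5 triethylsilyl ether of 4 (ethyl 2-(triethylsilyloxy) ester, C8 and C9 as in 4)
Conditions: Et3SiCl, imidazole, DMF, 0 °C to rt
Reagents that add atoms: triethylsilyl chloride, CC[Si](Cl)(CC)CC
Why: Standard silylation of a secondary alcohol; the triethylsilyl group is robust to the neutral and basic steps ahead yet falls off in dilute acid where the primary triisopropylsilyl ether stays.

Step 4
Reactants: 5 silyloxy ester
Product: 6 (2S,3R)-4-methyl-3-[(3S)-3-methyl-5-(triisopropylsilyloxy)pentyl]-2-(triethylsilyloxy)pent-4-enal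
Conditions: i-Bu2AlH (1.05 equiv), CH2Cl2, −78 °C; Rochelle salt
Reagents that add atoms: none
Why: Partial reduction of an α-silyloxy ester, whose tetrahedral aluminate is stable at −78 °C and releases the aldehyde only on work-up.

Step 5
Reactants: 6 α-silyloxy aldehyde
Product: 7 (2E)-6-methyl-5-[(3S)-3-methyl-5-(triisopropylsilyloxy)pentyl]-4-(triethylsilyloxy)hepta-2,6-dienal (C8 and C9 as in 4)
Conditions: Ph3P=CHCHO, toluene, 80 °C
Reagents that add atoms: (triphenylphosphoranylidene)acetaldehyde, O=CC=P(c1ccccc1)(c1ccccc1)c1ccccc1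
Why: Wittig olefination with a stabilised ylide, which should give the E-enal and add C6 and C5 without base strong enough to epimerise C8.

Step 6
Reactants: 7 enal
Product: 8 6-methyl-5-[(3S)-3-methyl-5-(triisopropylsilyloxy)pentyl]-4-(triethylsilyloxy)hept-6-enal (C8 and C9 as in 4)
Conditions: Hantzsch ester (1.1 equiv), dibenzylammonium trifluoroacetate (10 mol %), THF, rt
Reagents that add atoms: none
Why: Organocatalytic transfer hydrogenation through the iminium ion, which delivers hydride only to the conjugated C6=C7 bond and should leave the isopropenyl group and both silyl ethers untouched.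

Step 7
Reactants: 8 saturated aldehyde
Product: 9 1,1-dibromo-7-methyl-6-[(3S)-3-methyl-5-(triisopropylsilyloxy)pentyl]-5-(triethylsilyloxy)octa-1,7-diene (C8 and C9 as in 4)
Conditions: CBr4, PPh3, Et3N, CH2Cl2, 0 °C
Reagents that add atoms: carbon tetrabromide, BrC(Br)(Br)Br
Why: Ramirez dibromo-olefination (first stage of the Corey–Fuchs sequence) turns the C5 aldehyde into a gem-dibromoalkene whose carbon becomes C4; the amine buffers the acid that could cleave the triethylsilyl ether.

Step 8
Reactants: 9 gem-dibromoalkene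
Product: 10 (3Z)-3-bromo-9-methyl-8-[(3S)-3-methyl-5-(triisopropylsilyloxy)pentyl]-7-(triethylsilyloxy)deca-1,3,9-triene (vinyl group trans to C6)
Conditions: tributyl(vinyl)stannane, Pd2(dba)3 (cat.), tri(2-furyl)phosphine, toluene, 100 °C
Reagents that add atoms: tributyl(vinyl)stannane, C=C[Sn](CCCC)(CCCC)CCCC
Why: Trans-selective mono-Stille coupling of a 1,1-dibromoalkene: oxidative addition occurs at the less hindered C–Br bond trans to the alkyl chain, so the vinyl group (C3, C2) should land trans to C6.

Step 9
Reactants: 10 (Z)-2-bromo-1,3-diene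
Product: 11 methyl (2Z)-2-ethenyl-8-methyl-7-[(3S)-3-methyl-5-(triisopropylsilyloxy)pentyl]-6-(triethylsilyloxy)nona-2,8-dienoate (ester cis to C6)
Conditions: CO (1 atm), MeOH, Et3N, Pd(PPh3)4 (cat.), DMF, 60 °C
Reagents that add atoms: carbon monoxide, [C-]#[O+]; methanol, CO
Why: Palladium-catalysed alkoxycarbonylation of an alkenyl bromide proceeds with retention of alkene geometry, so the C19 ester should sit cis to the tether as the cycloaddition requires.

Step 10
Reactants: 11 triene ester
Product: 12 methyl 8α-(triethylsilyloxy)-15-(triisopropylsilyloxy)-17,18-dinorlabd-3-en-19-oate (5α-H, 9α-H, 10β-methyl, 13S)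
Conditions: toluene (0.005 M), BHT (cat.), sealed tube, 190 °C
Reagents that add atoms: none
Why: Thermal intramolecular Diels–Alder reaction (type 1) of a 1,3,9-decatriene: the s-cis diene C2=C3–C4=C5 and the isopropenyl dienophile C10=C1 combine suprafacially in one concerted, asynchronous step that forms C1–C2 and C5–C10 together. The closest known type is the thermal cyclisation of unactivated 3-substituted 1,3,9-decatrienes with a 1,1-disubstituted dienophile to angular-methyl trans-octalins. Ring A closes as a cyclohexene by the [4+2] union itself, with C3=C4 left conjugated to the ester, and ring B closes in the fused mode as the tether C6–C9 is zipped through the C5–C10 bond in a chair-like six-membered array. C10 and C5 are set here: the tether-exo, methyl-endo (anti) transition state gives the trans fusion, and the π-face is chosen by C9, whose side chain sits equatorial on the chair together with the C8 silyloxy group, because the other chair would place that silyloxy group syn-diaxial to the C10 methyl. The step needs fused over bridged regiochemistry (secured by the four-atom tether), the outward tether position on C4=C5 (secured in steps 8 and 9), trans over cis fusion (expected from the C4 substituent on the diene and the angular methyl, which disfavour the tether-endo transition state) and facial control (secured by the 8,9-syn pair from step 2). The C8 silyloxy group and the C3=C4 unsaturation are helpers that are converted later into the exocyclic methylene and the C4 quaternary centre.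

Step 11
Reactants: 12 bicyclic ester
Product: 14 8α-hydroxy-15-(triisopropylsilyloxy)-17,18-dinorlabd-3-en-19-oic acid, via lithium carboxylate 13 (not isolated)
Conditions: LiOH, THF/MeOH/H2O, 50 °C; then 1 M HCl to pH 1, rt
Reagents that add atoms: lithium hydroxide, [Li+].[OH-]
Why: Saponification of the still unhindered conjugated ester, then acid-mediated cleavage of the secondary triethylsilyl ether on acidification, the primary triisopropylsilyl ether being far slower to hydrolyse.

Step 12
Reactants: 14 hydroxy acid
Product: 15 8-oxo-15-(triisopropylsilyloxy)-17,18-dinorlabd-3-en-19-oic acid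
Conditions: Dess–Martin periodinane, NaHCO3, CH2Cl2, rt
Reagents that add atoms: none
Why: Dess–Martin oxidation of the secondary alcohol under buffered conditions that tolerate the free acid and the silyl ether; C9 next to the new ketone is epimerisable, but its equatorial side chain is the stable arrangement.

Step 13
Reactants: 15 keto acid
Product: 16 15-(triisopropylsilyloxy)-18-norlabda-3,8(17)-dien-19-oic acid
Conditions: Ph3PCH3Br (4.2 equiv), KN(SiMe3)2 (4 equiv), THF, 0 to 60 °C
Reagents that add atoms: methyltriphenylphosphonium bromide, C[P+](c1ccccc1)(c1ccccc1)c1ccccc1.[Br-]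
Why: Wittig methylenation of the 8-ketone with excess ylide; the conjugated acid is present as its carboxylate and is inert to the ylide.

Step 14
Reactants: 16 dienoic acid
Product: 18 15-(triisopropylsilyloxy)labd-8(17)-en-19-oic acid, via dilithium enediolate 17 (not isolated)
Conditions: Li, NH3(l)/THF, −78 °C; isoprene; MeI, −78 to −33 °C; NH4Cl
Reagents that add atoms: iodomethane, CI
Why: Birch-type reductive alkylation of an α,β-unsaturated acid: two-electron reduction and protonation at C3 give the exocyclic enediolate, which should be methylated at C4 from the α face (equatorial approach, away from the axial C10 methyl), leaving the carboxyl axial (C19) and the isolated C8 methylene untouched.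

Step 15
Reactants: 18 silyl ether acid
Product: 19 imbricatolic acid, (13S)-15-hydroxylabd-8(17)-en-19-oic acid
Conditions: Bu4NF, THF, rt; aq NH4Cl
Reagents that add atoms: none
Why: Fluoride cleavage of the primary triisopropylsilyl ether under non-acidic conditions that do not isomerise the exocyclic alkene.

Step 16
Reactants: 19 imbricatolic acid; 20 stearoyl chloride
Product: 21 (13S)-15-(octadecanoyloxy)labd-8(17)-en-19-oic acid (target)
Conditions: pyridine, CH2Cl2, 0 °C to rt; then H2O/THF, dilute acid wash
Reagents that add atoms: none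
Why: Acylation of the primary alcohol with an acid chloride; the axial tertiary C19 acid is acylated far more slowly, and any mixed anhydride is hydrolysed back to the free acid in the aqueous hold.

**Compound list**

1 | (S)-(−)-citronellol, (3S)-3,7-dimethyloct-6-en-1-ol | CC(C)=CCC[C@H](C)CCO | starting material
2 | (S)-citronellyl triisopropylsilyl ether | CC(C)=CCC[C@H](C)CCO[Si](C(C)C)(C(C)C)C(C)C | intermediate
3 | ethyl glyoxylate | CCOC(=O)C=O | starting material
4 | ethyl (2S,3R)-2-hydroxy-4-methyl-3-[(3S)-3-methyl-5-(triisopropylsilyloxy)pentyl]pent-4-enoate | CCOC(=O)[C@@H](O)[C@H](CC[C@H](C)CCO[Si](C(C)C)(C(C)C)C(C)C)C(C)=C | intermediate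
5 | triethylsilyl ether of 4 | CCOC(=O)[C@@H](O[Si](CC)(CC)CC)[C@H](CC[C@H](C)CCO[Si](C(C)C)(C(C)C)C(C)C)C(C)=C | intermediate
6 | (2S,3R)-4-methyl-3-[(3S)-3-methyl-5-(triisopropylsilyloxy)pentyl]-2-(triethylsilyloxy)pent-4-enal | O=C[C@@H](O[Si](CC)(CC)CC)[C@H](CC[C@H](C)CCO[Si](C(C)C)(C(C)C)C(C)C)C(C)=C | intermediate
7 | (2E)-6-methyl-5-[(3S)-3-methyl-5-(triisopropylsilyloxy)pentyl]-4-(triethylsilyloxy)hepta-2,6-dienal | O=C/C=C/[C@@H](O[Si](CC)(CC)CC)[C@H](CC[C@H](C)CCO[Si](C(C)C)(C(C)C)C(C)C)C(C)=C | intermediate
8 | 6-methyl-5-[(3S)-3-methyl-5-(triisopropylsilyloxy)pentyl]-4-(triethylsilyloxy)hept-6-enal | O=CCC[C@@H](O[Si](CC)(CC)CC)[C@H](CC[C@H](C)CCO[Si](C(C)C)(C(C)C)C(C)C)C(C)=C | intermediate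
9 | 1,1-dibromo-7-methyl-6-[(3S)-3-methyl-5-(triisopropylsilyloxy)pentyl]-5-(triethylsilyloxy)octa-1,7-diene | BrC(Br)=CCC[C@@H](O[Si](CC)(CC)CC)[C@H](CC[C@H](C)CCO[Si](C(C)C)(C(C)C)C(C)C)C(C)=C | intermediate
10 | (3Z)-3-bromo-9-methyl-8-[(3S)-3-methyl-5-(triisopropylsilyloxy)pentyl]-7-(triethylsilyloxy)deca-1,3,9-triene | C=C/C(Br)=C/CC[C@@H](O[Si](CC)(CC)CC)[C@H](CC[C@H](C)CCO[Si](C(C)C)(C(C)C)C(C)C)C(C)=C | intermediate
11 | methyl (2Z)-2-ethenyl-8-methyl-7-[(3S)-3-methyl-5-(triisopropylsilyloxy)pentyl]-6-(triethylsilyloxy)nona-2,8-dienoate | C=C/C(C(=O)OC)=C/CC[C@@H](O[Si](CC)(CC)CC)[C@H](CC[C@H](C)CCO[Si](C(C)C)(C(C)C)C(C)C)C(C)=C | intermediate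
12 | methyl 8α-(triethylsilyloxy)-15-(triisopropylsilyloxy)-17,18-dinorlabd-3-en-19-oate | CC[Si](CC)(CC)O[C@@H]1CC[C@@H]2[C@](C)(CCC=C2C(=O)OC)[C@H]1CC[C@H](C)CCO[Si](C(C)C)(C(C)C)C(C)C | intermediate
13 | lithium 8α-(triethylsilyloxy)-15-(triisopropylsilyloxy)-17,18-dinorlabd-3-en-19-oate | CC[Si](CC)(CC)O[C@@H]1CC[C@@H]2[C@](C)(CCC=C2C(=O)[O-])[C@H]1CC[C@H](C)CCO[Si](C(C)C)(C(C)C)C(C)C.[Li+] | intermediate
14 | 8α-hydroxy-15-(triisopropylsilyloxy)-17,18-dinorlabd-3-en-19-oic acid | O[C@@H]1CC[C@@H]2[C@](C)(CCC=C2C(=O)O)[C@H]1CC[C@H](C)CCO[Si](C(C)C)(C(C)C)C(C)C | intermediate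
15 | 8-oxo-15-(triisopropylsilyloxy)-17,18-dinorlabd-3-en-19-oic acid | O=C1CC[C@@H]2[C@](C)(CCC=C2C(=O)O)[C@H]1CC[C@H](C)CCO[Si](C(C)C)(C(C)C)C(C)C | intermediate
16 | 15-(triisopropylsilyloxy)-18-norlabda-3,8(17)-dien-19-oic acid | C=C1CC[C@@H]2[C@](C)(CCC=C2C(=O)O)[C@H]1CC[C@H](C)CCO[Si](C(C)C)(C(C)C)C(C)C | intermediate
17 | dilithium enediolate of 15-(triisopropylsilyloxy)-18-norlabd-8(17)-en-19-oic acid (C4=C19 enediolate) | C=C1CC[C@@H]2[C@](C)(CCCC2=C([O-])[O-])[C@H]1CC[C@H](C)CCO[Si](C(C)C)(C(C)C)C(C)C.[Li+].[Li+] | intermediate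
18 | 15-(triisopropylsilyloxy)labd-8(17)-en-19-oic acid | C=C1CC[C@@H]2[C@](C)(CCC[C@]2(C)C(=O)O)[C@H]1CC[C@H](C)CCO[Si](C(C)C)(C(C)C)C(C)C | intermediate
19 | imbricatolic acid, (13S)-15-hydroxylabd-8(17)-en-19-oic acid | C=C1CC[C@@H]2[C@](C)(CCC[C@]2(C)C(=O)O)[C@H]1CC[C@H](C)CCO | intermediate
20 | stearoyl chloride (octadecanoyl chloride) | CCCCCCCCCCCCCCCCCC(=O)Cl | starting material
21 | (13S)-15-(octadecanoyloxy)labd-8(17)-en-19-oic acid | C=C1CC[C@@H]2[C@](C)(CCC[C@]2(C)C(=O)O)[C@H]1CC[C@H](C)CCOC(=O)CCCCCCCCCCCCCCCCC | target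

**Step count and risks**

Total steps: 16. Longest linear sequence: 16 steps, from (S)-citronellol.

Steps most likely to fail:

1. Step 10. The 2-(methoxycarbonyl)diene may oligomerise by intermolecular Diels–Alder reaction faster than it closes onto the hindered 1,1-disubstituted dienophile, and the trans over cis preference may erode at 190 °C. Fallback, from 10 back to 12: the order of events is changed so that the cycloaddition is run on the bromodiene, which does not self-dimerise and keeps a substituent at C4. Compound 10 would be heated (toluene, BHT, propylene oxide, 200 °C) to give 4-bromo-8α-(triethylsilyloxy)-15-(triisopropylsilyloxy)-17,18,19-trinorlabd-3-ene F1. This alkenyl bromide would then be methoxycarbonylated (CO, MeOH, Et3N, Pd(PPh3)4, DMF, 70 °C) to give 12.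

2. Step 2. Facial and syn/anti control may be incomplete when a prenyl-type trisubstituted alkene is the ene donor, for instance through a stepwise cationic pathway at the Lewis acid. Fallback, from 2 back to 8: the C8–C9 bond would be made by a reagent-defined allylboration instead.
   - Ozonolysis of 2 (O3, CH2Cl2, −78 °C; Me2S) would give (4S)-4-methyl-6-(triisopropylsilyloxy)hexanal F2.
   - Stork–Zhao olefination ((1-iodoethyl)triphenylphosphonium iodide, NaN(SiMe3)2, THF, −78 °C) would give the (Z)-vinyl iodide triisopropyl{[(3S,6Z)-7-iodo-3-methyloct-6-en-1-yl]oxy}silane F3.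
   - Iodine–lithium exchange (t-BuLi, Et2O, −78 °C) and Matteson-type homologation with 2-(chloromethyl)-4,4,5,5-tetramethyl-1,3,2-dioxaborolane would give, with retention, the (Z)-allylboronate F4.
   - Allylboration of methyl 4-oxobutanoate catalysed by the (S)-enantiomer of 3,3'-bis(2,4,6-triisopropylphenyl)-BINOL phosphoric acid (toluene, −30 °C) should give, through the chair transition state of a Z-reagent, the syn hydroxy ester methyl 4-hydroxy-6-methyl-5-[(3S)-3-methyl-5-(triisopropylsilyloxy)pentyl]hept-6-enoate F5.
   - Silylation (Et3SiCl, imidazole) would give the triethylsilyl ether F6, and reduction with i-Bu2AlH at −78 °C would give 8.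

3. Step 8. Mono-selectivity may be lost (double coupling), or the product may dehydrobrominate to an enyne, and the alkene geometry may scramble at 100 °C. Fallback, from 8 back to 11: the geometry would be set by olefination instead of by site-selective coupling. Aldehyde 8 would undergo a Horner–Wadsworth–Emmons reaction with methyl bromo[bis(2,2,2-trifluoroethoxy)phosphoryl]acetate (made by bromination of the commercial Still–Gennari reagent; t-BuOK, 18-crown-6, THF, −78 °C) to give the (E)-α-bromoacrylate methyl (2E)-2-bromo-8-methyl-7-[(3S)-3-methyl-5-(triisopropylsilyloxy)pentyl]-6-(triethylsilyloxy)nona-2,8-dienoate F7, with the ester cis to the chain. Stille coupling with tributyl(vinyl)stannane (Pd2(dba)3, AsPh3, CuI, DMF, rt) would then give 11 with retention.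

**Further compounds**

F1 | step 10 | 4-bromo-8α-(triethylsilyloxy)-15-(triisopropylsilyloxy)-17,18,19-trinorlabd-3-ene | CC[Si](CC)(CC)O[C@@H]1CC[C@@H]2[C@](C)(CCC=C2Br)[C@H]1CC[C@H](C)CCO[Si](C(C)C)(C(C)C)C(C)C
F2 | step 2 | (4S)-4-methyl-6-(triisopropylsilyloxy)hexanal | O=CCC[C@H](C)CCO[Si](C(C)C)(C(C)C)C(C)C
F3 | step 2 | triisopropyl{[(3S,6Z)-7-iodo-3-methyloct-6-en-1-yl]oxy}silane | C/C(I)=C/CC[C@H](C)CCO[Si](C(C)C)(C(C)C)C(C)C
F4 | step 2 | (Z)-allylboronate, 2-[(2Z,6S)-2,6-dimethyl-8-(triisopropylsilyloxy)oct-2-en-1-yl]-4,4,5,5-tetramethyl-1,3,2-dioxaborolane | C/C(CB1OC(C)(C)C(C)(C)O1)=C/CC[C@H](C)CCO[Si](C(C)C)(C(C)C)C(C)C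
F5 | step 2 | methyl 4-hydroxy-6-methyl-5-[(3S)-3-methyl-5-(triisopropylsilyloxy)pentyl]hept-6-enoate (syn, C8 and C9 as in 8) | COC(=O)CC[C@@H](O)[C@H](CC[C@H](C)CCO[Si](C(C)C)(C(C)C)C(C)C)C(C)=C
F6 | step 2 | triethylsilyl ether of F5 | COC(=O)CC[C@@H](O[Si](CC)(CC)CC)[C@H](CC[C@H](C)CCO[Si](C(C)C)(C(C)C)C(C)C)C(C)=C
F7 | step 8 | methyl (2E)-2-bromo-8-methyl-7-[(3S)-3-methyl-5-(triisopropylsilyloxy)pentyl]-6-(triethylsilyloxy)nona-2,8-dienoate | Br/C(C(=O)OC)=C/CC[C@@H](O[Si](CC)(CC)CC)[C@H](CC[C@H](C)CCO[Si](C(C)C)(C(C)C)C(C)C)C(C)=C
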